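I decided to keep books on the reagent: a mole of it stands free, or in mono adduct, or as the second of two in bis adduct.

| setting | Wednesday's | Friday's | autumn | dusk | spring |
|---|---|---|---|---|---|
| substrate | 0.17 M (in portions, 3) | 0.17 M (in portions, 3) | 0.17 M (in portions, 3) | 0.17 M (in portions, 3) | 0.17 M (in portions, 3) |
| reagent | 0.11 M | 1 M | 0.204 M | 0.0850 M | 0.680 M |
| remark | run made earlier; portions every 2.0 min | run made earlier; portions every 2.0 min | the portions of substrate follow each other after 2.0 min, the first at the start | the portions of substrate follow each other after 2.0 min, the first at the start | the portions of substrate follow each other after 2.0 min, the first at the start |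
| time |  |  | 12 min | 12 min | 12 min |

| run | time / min | bis adduct / % | substrate / % |
|---|---|---|---|
| Wednesday's | 0.667 | 0.7 | 26.1 |
| Wednesday's | 1.33 | 1.4 | 21.3 |
| Wednesday's | 2.50 | 2.0 | 44.2 |
| Wednesday's | 4.00 | 2.5 | 32.5 |
| Wednesday's | 8.00 | 1.9 | 45.5 |
| Friday's | 1.50 | 20.0 | 0 |
| Friday's | 3.00 | 37.6 | 1.2 |
| Friday's | 5.00 | 52.9 | 2.3 |
| Friday's | 6.00 | 53.3 | 0.3 |
| Friday's | 8.00 | 52.3 | 0 |

(scatter of a reading: 0.3 percentage points)



* which of these holds the largest part of the substrate at the end of autumn (mono adduct / bis adduct / substrate)
* which of these holds the largest part of the substrate at the end of dusk (mono adduct / bis adduct / substrate)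
* which of these holds the largest part of the substrate at the end of spring (mono adduct / bis adduct / substrate)
* amount of bis adduct at the end of autumn, in percent of the substrate charged

Friday's bis adduct read 52.9 % at 5.00 min and 52.3 % at 8.00 min, with substrate reading 0 %. I therefore took the remainder as mono adduct, and the ledger left 0.741 M of reagent free. From that reading I kept 1.48 L mol⁻¹ as the bis constant, the ratio of bis adduct to mono adduct per unit of free reagent, an equilibrium constant. Wednesday's first portion had fallen to 26.1 % of the charge by 0.667 min, which reads as 3.33 L mol⁻¹ min⁻¹ for the first addition.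

In autumn the reagent exceeds the substrate by a gap of 0.0340 M. Free reagent minus free substrate equals that gap less the bis adduct. For such a pair the second-order law gives free substrate as the gap over [r·exp(k·gap·t) − 1], where k is the rate constant of the first addition, r is the starting ratio of reagent to substrate, and t runs from the mean portion, here 10.0 min. Ignoring bis adduct, I got 0.0125 M of substrate, 0.0465 M of reagent and, by the constant, 0.0101 M of bis adduct. Entering that shrank the gap to 0.0239 M, leaving 0.0156 M of substrate, 0.0395 M of reagent and 0.008522 M of bis adduct. My autumn answer was thus 5.01 % bis adduct, with mono adduct leading at 85.8 %.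

Dusk holds 0.500 equivalents, so there reagent is the limiting reagent and at least 50.0 % of the substrate stays unreacted: I chose substrate. In spring, once substrate has gone, free reagent is at most 0.510 M, and on that amount my constant, itself a reading, gives an estimated ratio of 0.755, below one: I chose mono adduct.

The forecast named mono adduct, substrate and mono adduct with 5.2 % of bis adduct in autumn, starting from “Friday's bis adduct plateaus near 53% despite excess reagent”, a little above my figure.

Autumn ended with 82.5 % mono adduct, 9.84 % substrate and 5.64 % bis adduct; dusk led with substrate at 52.0 %, spring with mono adduct at 50.6 %.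

    substrate + reagent → mono adduct (k = 0.0600 M⁻¹ s⁻¹)
    reagent + mono adduct ⇌ bis adduct (K = 1.80 M⁻¹, k = 0.150 M⁻¹ s⁻¹)
    bis adduct ⇌ isomer of the product (K = 0.830, k = 5.50 × 10⁻⁴ s⁻¹)

In autumn at 3.46 min the reagent had a half-life of 5.2 min by the first addition, while the bis adduct had one of 21 min by its forward step to the isomer of the product alone, a slower drain. By 12.0 min that isomer, an entry my ledger lacked, held 1.98 % beside 5.64 % bis adduct. The bis constant on autumn's 0.0378 M of free reagent gives a ratio of 0.0559, against 0.0683 in the flask. The neighbour charged with 0.068 M of substrate kept 60 % of its reagent, so the constant gives 0.181, and that flask stood at 0.219, with 17.0 % bis adduct.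

The readings stem from a simulated flask from invented constants, noise included.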